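(The runs were computed on assumed constants; the scatter is artificial.)

Starting material is the molecule I follow, and the flask asked about is the violet run itself, carried on to 15 d.

- violet: starting material 0.10 M; protic impurity 0.010 M; free catalyst 4.9 mol% (in portions, 4); stray impurity 1 mM; the very flask that is asked about, followed so far; portions every 10 h
- flask: starting material 0.10 M; protic impurity 0.0100 M; free catalyst 4.9 mol% (in portions, 4); stray impurity 1.0 mM; time 15 d; the portions of free catalyst follow each other after 10 h, the first at the start

violet run (percent of the starting material charged)

| time / d | starting material / % | target / % | side product / % |
|---|---|---|---|
| 0.333 | 31.3 | 0 | 62.4 |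
| 0.625 | 9.5 | 2.3 | 80.0 |
| 1.04 | 3.1 | 1.4 | 86.5 |
| 1.67 | 0 | 0.5 | 87.1 |
| 2.50 | 0.5 | 2.1 | 88.2 |
| 5.00 | 0.5 | 1.9 | 88.5 |

(standard deviation of a reading: 1 percentage point)

- reactions considered so far: starting material -> side product; free catalyst + stray impurity -> spent catalyst A; starting material + protic impurity -> quenched substrate; free catalyst -> spent catalyst B; starting material + free catalyst -> free catalyst + target
- the reaction counts as stopped when no species that holds the starting material changes by six tenths of a point or more over the second half of the time

1. which holds at 15 d: what has brought the reaction to rest, or that it has not come to rest (all of the starting material has reacted / it is still moving)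
2. how much of the starting material has reacted by 15 d
3. how much target there is at 15 d, in percent of the starting material charged
4. how much side product there is at 15 d, in percent of the starting material charged

My molecule stands at a fork. I book 10.0 % of the charge as quenched by protic impurity, so 90.0 % remains for target and side product. The first reading gives a pseudo-first-order decay constant of 3.49 d⁻¹. Its half-life of 0.199 d is far shorter than 15 d, so I expect no starting material at the end. Between additions, a fraction 0.234 of it survives.

Now the catalyst. That first reading shows target at 0 %, so I let stray impurity take 20.4 % of the catalyst charge out of the first portion, which holds 25.0 %. I call 12.1 % the catalyst met, the share of the catalyst charge that enters free of stray impurity, each portion weighed by the starting material present at its addition. So I expect little target.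

The size comes from the last two readings, whose mean is 2.00 %. This is my weak link, since each reading scatters by 1 percentage point. Adding the reading at 1.67 d gives a mean of 3 readings, 1.50 %, good to about 0.58 points. I commit to that target and 88.5 % side product.

The forecast, a little above me on target, says all of the starting material has reacted, 100 % reacted, target 1.8 % and side product 88.2 %, noting “No listed reaction consumes target or side product”.

The flask gives all of the starting material has reacted, with 100 % reacted, target 1.78 % and side product 88.4 %.

    starting material → side product (k = 0.132 h⁻¹)
    free catalyst + stray impurity → spent catalyst A (k = 3900 L mol⁻¹ h⁻¹)
    starting material + protic impurity → quenched substrate (k = 6.39 L mol⁻¹ h⁻¹)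
    free catalyst → spent catalyst B (k = 0.125 h⁻¹)
    starting material + free catalyst → free catalyst + target (k = 7.31 L mol⁻¹ h⁻¹)

At 0.205 d the step to side product has a half-life of 0.22 d, shorter than the 0.81 d of the catalysed step with the whole catalyst charge present at once. Scaled by the catalyst met, these give target-to-side-product odds, a selectivity factor, of 0.0329, and this flask stands at 0.0201.

The neighbour flask with 0.25 M of starting material has catalyst 2.50 times as concentrated, and stray impurity takes less of its charge, so its catalyst met is 24.4 %. With the survival fraction unchanged, both factors raise the odds to 0.101, or 8.82 % target, and that neighbour flask gives 7.87 %.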